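Slowness can be counted per enzyme: take the target made per hour, divide it by the enzyme charged, and you have a figure that stays put under a change of charge if each enzyme works for itself, and drifts if it does not. Gamma, with 24% after 1.333 h, has averaged 514 h⁻¹ since its start, and this is its turnover per charged enzyme. Alpha, with 19% after 1.33 h, has averaged 408 h⁻¹, so the reading for gamma over alpha is 1.26.

| flask | starting material | enzyme | remark |
|---|---|---|---|
| gamma | 0.010 M | 0.035 mol% | the very flask that is asked about, followed so far |
| alpha | 0.0050 M | 0.035 mol% | run made earlier |
| flask | 0.010 M | 0.035 mol% |  |

gamma run (percent of the starting material charged)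

| time / min | target / % |
|---|---|
| 6.00 | 7 |
| 12.0 | 6 |
| 25.0 | 11 |
| 50.0 | 17 |
| 80.0 | 24 |

alpha run (percent of the starting material charged)

| time / h | target / % |
|---|---|
| 0.500 | 5 |
| 1.33 | 19 |
| 2.50 | 32 |
| 4.00 | 46 |
| 6.00 | 67 |

(readings scatter by 2 percentage points)

1. factor on the rate of making target when 20% of the starting material are converted if enzyme is charged twice over
2. factor on the rate when 20% of the starting material are converted if enzyme is charged at 0.2 mol% instead



If that gain belonged to the enzyme, doubling the charge would multiply the rate by 2.52. But alpha has half the starting material of gamma and half its enzyme, so the two changes cannot be separated. The scatter also gives the ratio an uncertainty of 0.169, which leaves it less than two uncertainties from equal turnover. So solve the ends instead. In a round where each enzyme works for itself, thin starting material gives a rate proportional to enzyme times starting material, and thick starting material holds every enzyme as complex, with a rate proportional to enzyme. Both ends are first order in enzyme, and so is any join between them. At fixed starting material the turnover should then stay put, and I would commit to 2.00 and 5.71.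

The forecast stands higher than my reckoning, at 3.2 and 19, “suggesting dimer-like or cooperative activation”.

The flask gives 2.11 and 6.49.

    starting material + enzyme ⇌ complex (K = 650 M⁻¹, k = 6150 M⁻¹ s⁻¹)
    complex ⇌ enzyme + target (K = 0.490 M, k = 0.192 s⁻¹)
    2 enzyme → spent catalyst (k = 16.3 M⁻¹ s⁻¹)
    enzyme ⇌ dormant form (K = 1.50, k = 7.41 × 10⁻⁴ s⁻¹)

At 1.10 h the flask runs at 475 h⁻¹ per charged enzyme. The doubled charge multiplies that turnover by 1.05, and the charge of 0.2 mol% multiplies it by 1.14. One part of why the drift stays this small, though not the main reason, shows in the simulated run without the return of dormant form to enzyme: there the apparent order in enzyme at that conversion climbs from 1.1 to 1.6.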